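**Plan**
- Retrosynthesis: the two acetates and the free ring C5 hydroxyl go back to a protected phenol/carbinol array, and the carbinol C–O bond goes back to a C–B bond. Two C–C bonds are then cut together: ring C1–chain C1 (aryl to benzylic CH2) and chain C2–chain C3 (carbinol carbon to undecyl).
- Enabling feature: the carbinol carbon (chain C2) sits between the benzylic CH2 (chain C1, on ring C1 of the benzene ring) and the undecyl chain. This two-carbon unit, with an aryl group on one end and an alkyl group plus a heteroatom on the other, is what a vinylboron unit delivers in a conjunctive coupling.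
- Forward: 5-bromovanillin gives the 1-bromo-2-(methoxymethoxy)-3-methoxy-5-benzyloxy arene in three steps, and 1-bromoundecane gives its Grignard reagent. Both are joined with vinylboronic acid pinacol ester in one palladium-catalysed operation. No ring is formed at any stage; the benzene ring is bought.
- Stereochemistry: the single stereocentre (chain C2, R) is created in the coupling by the chiral MandyPhos–palladium catalyst as a C–B bond and passed to C–O by stereoretentive oxidation.
- End game: MOM removal, acetylation of the ring C2 hydroxyl and the carbinol, then hydrogenolysis of the ring C5 benzyl ether.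

Key step: step 5

Assumption: the (Rp,Rp) antipode of MandyPhos (2,2′-bis[α-(dimethylamino)benzyl]-1,1′-bis(diphenylphosphino)ferrocene) is taken as the one that gives the R boronate with a primary alkyl migrating group. The sense is to be confirmed on a pilot run (oxidation, Mosher ester analysis), and the (Sp,Sp) antipode is used instead if it proves opposite.

**Route**

Step 1
Reactants: 1 5-bromovanillin
Product: 2 3-bromo-5-methoxy-4-(methoxymethoxy)benzaldehyde
Conditions: MOMCl, i-Pr2NEt, CH2Cl2, 0 °C → rt
Reagents that add atoms: chloromethyl methyl ether (MOMCl), COCCl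
Why: O-alkylation of the acidic, doubly ortho-substituted phenol with the highly reactive α-chloro ether (Williamson-type acetal formation) should be clean, since the aldehyde is inert to the amine base.

Step 2
Reactants: 2 3-bromo-5-methoxy-4-(methoxymethoxy)benzaldehyde
Product: 4 3-bromo-5-methoxy-4-(methoxymethoxy)phenol, via aryl formate 3 (not isolated)
Conditions: mCPBA, CH2Cl2, 0 °C → rt; aq. NaHCO3 wash; then K2CO3 (cat.), MeOH, rt
Reagents that add atoms: 3-chloroperoxybenzoic acid (mCPBA), OOC(=O)c1cccc(Cl)c1
Why: In this Baeyer–Villiger oxidation (Dakin-type) the aryl group carrying a para alkoxy donor should migrate in preference to hydride to give the formate, which mild methanolysis cleaves; the MOM acetal, methyl ether and bromide are inert to the peracid.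

Step 3
Reactants: 4 3-bromo-5-methoxy-4-(methoxymethoxy)phenol
Product: 5 5-(benzyloxy)-1-bromo-3-methoxy-2-(methoxymethoxy)benzene
Conditions: BnBr, K2CO3, DMF, rt
Reagents that add atoms: benzyl bromide, BrCc1ccccc1
Why: Williamson ether synthesis on an unhindered phenoxide (both ortho positions carry hydrogen) should be straightforward, and the MOM acetal is stable to base.

Step 4
Reactants: 6 1-bromoundecane
Product: 7 undecylmagnesium bromide
Conditions: Mg turnings, I2 (cat.), THF, rt → 45 °C; titrate before use
Reagents that add atoms: magnesium, [Mg]
Why: Grignard formation by insertion of magnesium metal into a primary C–Br bond is reliable in THF, and slow addition of the bromide limits Wurtz coupling.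

Step 5
Reactants: 8 vinylboronic acid pinacol ester; 7 undecylmagnesium bromide; 5 5-(benzyloxy)-1-bromo-3-methoxy-2-(methoxymethoxy)benzene
Product: 10 (R)-2-{1-[5-(benzyloxy)-3-methoxy-2-(methoxymethoxy)phenyl]tridecan-2-yl}-4,4,5,5-tetramethyl-1,3,2-dioxaborolane, via boron ate complex 9 (not isolated)
Conditions: 8 (1.3 equiv), 7 (1.2 equiv), THF, 0 °C → rt; then NaOTf (2 equiv), Pd(OAc)2 (2 mol%), (Rp,Rp)-MandyPhos (2.4 mol%), 5 (1.0 equiv), THF, 60 °C
Reagents that add atoms: none
Why: Addition of 7 to the vacant boron orbital of 8 gives the four-coordinate boronate 9, while oxidative addition of 5 to zerovalent palladium and bromide removal by NaOTf give a cationic divalent arylpalladium complex that binds the vinyl group of 9. The undecyl group then shifts from boron to the α-carbon anti to palladium as the β-carbon bonds to the metal (metal-induced 1,2-metallate rearrangement), and reductive elimination joins ring C1 to chain C1, so both new C–C bonds (ring C1–chain C1 and chain C2–C3) arise in one catalytic cycle. The closest known reaction type is the palladium/MandyPhos-catalysed enantioselective conjunctive cross-coupling of vinylboron ate complexes, for which a primary alkyl migrating group with an aryl electrophile is the standard pairing. No ring is closed. The new stereocentre at chain C2 (the C–B carbon) is controlled only by the chiral bisphosphine, which selects the alkene face that palladium binds, since the substrates carry no other stereocentre. The step needs the metallate shift to outrun direct Suzuki transfer of undecyl or vinyl and β-hydride elimination; a fully formed ate complex (8 in slight excess over 7), halide scavenging by NaOTf, the unhindered monosubstituted vinyl group and the wide-bite-angle ligand secure this, and regiochemistry is fixed because migration can only end on the boron-bearing carbon.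

Step 6
Reactants: 10 (R)-2-{1-[5-(benzyloxy)-3-methoxy-2-(methoxymethoxy)phenyl]tridecan-2-yl}-4,4,5,5-tetramethyl-1,3,2-dioxaborolane
Product: 11 (R)-1-[5-(benzyloxy)-3-methoxy-2-(methoxymethoxy)phenyl]tridecan-2-ol
Conditions: 30% H2O2, 3 M NaOH, THF, 0 °C → rt
Reagents that add atoms: hydrogen peroxide, OO
Why: In this boronate oxidation the hydroperoxide adds to boron and the carbon migrates from boron to oxygen with retention, so the R boronate should give the R carbinol; the aryl ethers and the acetal are inert to basic peroxide.

Step 7
Reactants: 11 (R)-1-[5-(benzyloxy)-3-methoxy-2-(methoxymethoxy)phenyl]tridecan-2-ol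
Product: 12 4-(benzyloxy)-2-[(2R)-2-hydroxytridecyl]-6-methoxyphenol
Conditions: conc. HCl (cat.), MeOH, 40 °C
Reagents that add atoms: none
Why: Acid-catalysed acetal exchange passes the methoxymethyl group to methanol and frees the phenol, while the benzyl and methyl ethers survive dilute acid and the non-benzylic secondary carbinol cannot ionise, so the stereocentre is untouched.

Step 8
Reactants: 12 4-(benzyloxy)-2-[(2R)-2-hydroxytridecyl]-6-methoxyphenol
Product: 13 (R)-1-[2-acetoxy-5-(benzyloxy)-3-methoxyphenyl]tridecan-2-yl acetate
Conditions: Ac2O, pyridine, DMAP (cat.), CH2Cl2, rt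
Reagents that add atoms: acetic anhydride, CC(=O)OC(C)=O
Why: DMAP-catalysed O-acylation (nucleophilic catalysis) should esterify both the hindered phenol and the secondary alcohol, with no bond to the stereocentre broken.

Step 9
Reactants: 13 (R)-1-[2-acetoxy-5-(benzyloxy)-3-methoxyphenyl]tridecan-2-yl acetate
Product: 14 (R)-1-(2-acetoxy-5-hydroxy-3-methoxyphenyl)tridecan-2-yl acetate
Conditions: H2 (1 atm), 10% Pd/C, EtOAc, rt
Reagents that add atoms: none
Why: Catalytic hydrogenolysis cleaves the benzyl aryl ether selectively, and the aprotic solvent keeps the aryl acetate from solvolysis while the alkyl acetate and the arene are inert at 1 atm.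

**Compound list**
1 | 5-bromovanillin (3-bromo-4-hydroxy-5-methoxybenzaldehyde) | COc1cc(C=O)cc(Br)c1O | starting material
2 | 3-bromo-5-methoxy-4-(methoxymethoxy)benzaldehyde | COCOc1c(Br)cc(C=O)cc1OC | intermediate
3 | 3-bromo-5-methoxy-4-(methoxymethoxy)phenyl formate | COCOc1c(Br)cc(OC=O)cc1OC | intermediate (not isolated)
4 | 3-bromo-5-methoxy-4-(methoxymethoxy)phenol | COCOc1c(Br)cc(O)cc1OC | intermediate
5 | 5-(benzyloxy)-1-bromo-3-methoxy-2-(methoxymethoxy)benzene | Brc1cc(OCc2ccccc2)cc(OC)c1OCOC | intermediate
6 | 1-bromoundecane | CCCCCCCCCCCBr | starting material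
7 | undecylmagnesium bromide | CCCCCCCCCCC[Mg]Br | intermediate
8 | vinylboronic acid pinacol ester (4,4,5,5-tetramethyl-2-vinyl-1,3,2-dioxaborolane) | C=CB1OC(C)(C)C(C)(C)O1 | starting material
9 | bromomagnesium undecyl(vinyl)(pinacolato)borate | CCCCCCCCCCC[B-]1(C=C)OC(C)(C)C(C)(C)O1.[Mg+]Br | intermediate (not isolated)
10 | (R)-2-{1-[5-(benzyloxy)-3-methoxy-2-(methoxymethoxy)phenyl]tridecan-2-yl}-4,4,5,5-tetramethyl-1,3,2-dioxaborolane | CCCCCCCCCCC[C@H](Cc1cc(OCc2ccccc2)cc(OC)c1OCOC)B1OC(C)(C)C(C)(C)O1 | intermediate
11 | (R)-1-[5-(benzyloxy)-3-methoxy-2-(methoxymethoxy)phenyl]tridecan-2-ol | CCCCCCCCCCC[C@H](Cc1cc(OCc2ccccc2)cc(OC)c1OCOC)O | intermediate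
12 | 4-(benzyloxy)-2-[(2R)-2-hydroxytridecyl]-6-methoxyphenol | CCCCCCCCCCC[C@H](Cc1cc(OCc2ccccc2)cc(OC)c1O)O | intermediate
13 | (R)-1-[2-acetoxy-5-(benzyloxy)-3-methoxyphenyl]tridecan-2-yl acetate | CCCCCCCCCCC[C@H](Cc1cc(OCc2ccccc2)cc(OC)c1OC(C)=O)OC(C)=O | intermediate
14 | (R)-1-(2-acetoxy-5-hydroxy-3-methoxyphenyl)tridecan-2-yl acetate | CCCCCCCCCCC[C@H](Cc1cc(O)cc(OC)c1OC(C)=O)OC(C)=O | target

**Step count**
Total: 9 steps. Longest linear sequence: 8 steps (steps 1, 2, 3, 5, 6, 7, 8, 9 from 5-bromovanillin); the Grignard branch (step 4) joins at step 5.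

**Steps most likely to fail, with fallbacks**

Step 5. Oxidative addition of the electron-rich, ortho-alkoxy aryl bromide may be slow, so that direct transmetalation of the ate complex, residual halide inhibition of the metallate shift or insufficient facial discrimination takes over. The fallback sets out from 5 and returns at 11, and buys the stereocentre instead of making it by catalysis. Bromine–lithium exchange on 5 (n-BuLi, THF, −78 °C) would give [5-(benzyloxy)-3-methoxy-2-(methoxymethoxy)phenyl]lithium F1. This would open (R)-2-undecyloxirane F2 at its terminal carbon in the presence of BF3·OEt2 at −78 °C. F2 would come from Jacobsen hydrolytic kinetic resolution of commercial racemic 1,2-epoxytridecane, using the chiral (salen)Co(OAc) antipode that leaves the R epoxide and 0.55 equiv of water. Because the epoxide stereocentre is not touched, alcohol 11 would form directly and steps 4 to 6 fall away.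

Step 2. Hydride may migrate in place of the aryl group, giving the benzoic acid, or the acid by-product may strip the MOM acetal and open the way to quinone formation. The fallback sets out from 1 and returns at 4, and moves the oxidation to the free phenol, where the Dakin reaction is most reliable.
- Alkaline hydrogen peroxide (NaOH, H2O2, water, then acidic work-up) would convert 1 into 2-bromo-6-methoxybenzene-1,4-diol F3.
- TBSCl and imidazole at 0 °C should silylate the unhindered 4-hydroxyl in preference to the one flanked by bromine and methoxy, giving 2-bromo-4-[(tert-butyldimethylsilyl)oxy]-6-methoxyphenol F4.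
- MOMCl and i-Pr2NEt would then cap the hindered phenol to give [3-bromo-5-methoxy-4-(methoxymethoxy)phenoxy](tert-butyl)dimethylsilane F5.
- Bu4NF in THF would release phenol 4.

Step 7. The oxocarbenium fragment released from the MOM group may be recaptured by the neighbouring phenol and carbinol oxygens as a cyclic formaldehyde acetal, or may alkylate the electron-rich ring. The fallback sets out from 11 and returns at 13, and changes the order of events so that no free diol meets the acid.
- Ac2O, pyridine and DMAP would first convert 11 into (R)-1-[5-(benzyloxy)-3-methoxy-2-(methoxymethoxy)phenyl]tridecan-2-yl acetate F6.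
- The MOM group would then be removed under aprotic conditions with a thiol trap (ZnBr2, n-PrSH, CH2Cl2, 0 °C) to give (R)-1-[5-(benzyloxy)-2-hydroxy-3-methoxyphenyl]tridecan-2-yl acetate F7.
- Acetylation of the phenol (Ac2O, pyridine, DMAP) would give 13.

**Further compounds**
F1 | step 5 | [5-(benzyloxy)-3-methoxy-2-(methoxymethoxy)phenyl]lithium | [Li]c1cc(OCc2ccccc2)cc(OC)c1OCOC
F2 | step 5 | (R)-2-undecyloxirane | CCCCCCCCCCC[C@@H]1CO1
F3 | step 2 | 2-bromo-6-methoxybenzene-1,4-diol | COc1cc(O)cc(Br)c1O
F4 | step 2 | 2-bromo-4-[(tert-butyldimethylsilyl)oxy]-6-methoxyphenol | COc1cc(O[Si](C)(C)C(C)(C)C)cc(Br)c1O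
F5 | step 2 | [3-bromo-5-methoxy-4-(methoxymethoxy)phenoxy](tert-butyl)dimethylsilane | COCOc1c(Br)cc(O[Si](C)(C)C(C)(C)C)cc1OC
F6 | step 7 | (R)-1-[5-(benzyloxy)-3-methoxy-2-(methoxymethoxy)phenyl]tridecan-2-yl acetate | CCCCCCCCCCC[C@H](Cc1cc(OCc2ccccc2)cc(OC)c1OCOC)OC(C)=O
F7 | step 7 | (R)-1-[5-(benzyloxy)-2-hydroxy-3-methoxyphenyl]tridecan-2-yl acetate | CCCCCCCCCCC[C@H](Cc1cc(OCc2ccccc2)cc(OC)c1O)OC(C)=O
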